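All constants were set for the occasion; the rest is arithmetic.

I began with the leftover: how much substrate would still stand in each flask after 10 h?

| flask | substrate | free catalyst | time | remark |
|---|---|---|---|---|
| larch | 0.27 M (fed, over 20 min) | 0.5 mol% | 10 h | the fed solution adds 0.20 times the starting volume |
| alder | 0.27 M (fed, over 20 min) | 0.8 mol% | 10 h | the fed solution adds 0.20 times the starting volume |
| ash | 0.27 M (fed, over 20 min) | 1.2 mol% | 10 h | the fed solution adds 0.20 times the starting volume |

    substrate + free catalyst → catalyst intermediate A (k1 = 17 L mol⁻¹ min⁻¹)
    catalyst intermediate A → catalyst intermediate B (k2 = 0.77 min⁻¹)
    catalyst intermediate B → free catalyst + product (k3 = 0.21 min⁻¹)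
    2 catalyst intermediate A ⇌ resting dimer, settled at all times (K4 = 2900 L mol⁻¹)

- in percentages every species weighs as the substrate in it: one resting dimer counts as two
- for a step with 2 of a species take k times the square, and two of it per event
- charges are per starting volume, the dose included; the dosed solution carries all of it
- "hardly changes" means that all values lie within two and a half points (for a concentration: within two and a half percent of the largest)
- run time (larch): 10 h

- amount of product at the end, in percent of the substrate charged for larch, alder, ash, in this order
- the course of these numbers from the first flask to the last (rises all the way / falls all the way / rises, then falls / falls, then rises / hardly changes)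

I built larch up one process at a time. With the release of product from catalyst intermediate B alone, each catalyst turns over at 0.21 min⁻¹, and the yield is that constant times loading times run time, 63.0%. Adding the conversion of catalyst intermediate A, which is faster than the release, so that the release stays the rate-limiting step, lengthens one round to 6.06 min and lowers the yield to 49.5%.

Next came the resting dimer, which takes catalyst out of the round. Its measure is the half-dimer level, 7.51 mM: one plus the ratio of the conversion constant to the release constant, squared, over the dimer constant, which is the total catalyst at which the resting dimer holds half of it, free catalyst being set aside in this reckoning. For any other total, with free catalyst still set aside and catalyst intermediates A and B in their steady ratio, the dimer's share divided by the share in those two intermediates squared equals 2 times the catalyst over this level.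

After the feed, larch holds 1.12 mM of catalyst, so the dimer's share is 19.4% and the yield falls to 39.9%. Binding of substrate, reckoned with the whole charge unconverted in the final volume, adds 0.261 min to the round, which gives 38.2% for larch. The feed lasts 20 min, far shorter than the run, so I left it out.

The same steps gave a dimer share of 26.1% and a yield of 56.1% for alder. For ash, with 2.70 mM of catalyst, they gave 32.6% and 76.7%. My row therefore rose, but from larch to ash the yield grew 2.01 times while the loading grew 2.40 times.

The forecast gave 37.8%, 55.3% and 75.4%, and its course rises all the way. For ash this stood lower than my figure. Its ground was: “The dimer term matters, so rate grows less than proportionally with catalyst”.

The flasks gave 38.1%, 55.9% and 76.1% of product, so the course rises all the way, and larch kept 61% of its substrate. In larch at the end, the half-life of catalyst intermediate B by release, 3.30 min, was longer than the 0.90 min of catalyst intermediate A by conversion and the 0.30 min of free catalyst by binding, and catalyst intermediate B held 60.4% of the larch catalyst. Larch stood at 14.9% of the half-dimer level and ash at 36.0%, and after 5.00 h the resting dimer held 18.1% of the larch catalyst and 30.4% of the ash catalyst.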